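All runs stem from a simulated flask for an exercise.

1. I started from a one-step world: a first end group meets a second end group and makes a link, and each link costs one of each.

| flask | first end groups | second end groups | temperature | remark | time |
|---|---|---|---|---|---|
| ash | 0.022 M | 0.11 M | −15 °C | run made earlier |  |
| cedar | 0.050 M | 0.11 M | 0 °C | run made earlier |  |
| alder | 0.073 M | 0.11 M | −15 °C | run made earlier |  |
| delta | 0.025 M | 0.110 M | 0 °C |  | 12 h |
| beta | 0.10 M | 0.110 M | 0 °C |  | 25 h |

- ash (time / h: links / %, first end groups / %): 3.00: 5.4, 81.6; 5.00: 8.7, 71.8; 10.0: 15.1, 54.9; 20.0: 23.4, 38.6; 40.0: 36.4, 27.6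
- cedar (time / h: links / %, first end groups / %): 1.33: 11.5, 60.2; 2.50: 19.6, 49.3; 5.00: 30.3, 40.1; 10.0: 47.6, 31.3; 20.0: 67.2, 18.6
- alder (time / h: links / %, first end groups / %): 3.00: 5.5, 81.4; 5.00: 8.2, 71.7; 10.0: 14.5, 54.8; 20.0: 23.0, 39.2; 40.0: 33.9, 29.0

(standard deviation of a reading: 0.3 percentage points)



1. which one finishes higher in amount of links, in percent of the first end groups charged ("neither" within 2 percentage points) (delta / beta / neither)
2. amount of links at the end, in percent of the first end groups charged, delta
3. amount of links at the end, in percent of the first end groups charged, beta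

2. The readings broke that world for first end groups: in the ash run at 10.0 h, 30.0 % of the charge was neither free nor linked. I kept its bookkeeping for second end groups.

3. In beta 0.909 was the drain, the charge of first end groups over the charge of second end groups. The reserve, the fraction of second end groups still free, is then one minus drain times links, with links as a fraction of the first charge.

4. Ash and alder looked nearly the same: at 3.00 h they held 5.4 % and 5.5 % links. Their drains were 0.200 and 0.664, however, so at 40.0 h their reserves were 92.7 % and 77.5 %. Ash stayed close to pseudo-first-order. From 20.0 h to 40.0 h, alder's gain in links read 0.838 of ash's, while alder's reserve read 0.889 of ash's at the start of that stretch and 0.836 at its end. So alder ended lower, with 33.9 % links against 36.4 %.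

5. Delta's drain was 0.227. Beta had twice delta's time, but 4.00 times its drain. Cedar, at their temperature with a drain of 0.455, gained 20 percentage points from 10.0 h to 20.0 h, with its reserve reading 69.5 % at the end of that stretch. On that gain I expected beta to lead.

6. The forecast gave 55 % (52 % to 58.5 %) for delta and 65 % (60 % to 70 %) for beta, so beta higher, noting that “Alder's links lag slightly at high conversion”.

7. Delta gave 55.3 % and beta 64.6 %, so beta finished higher by 9.3 points. The equations behind the readings:

    first end groups ⇌ dormant form (K = 0.650, k = 0.440 h⁻¹, Ea = 83.0 kJ mol⁻¹, ΔH = −22.0 kJ mol⁻¹)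
    first end groups + second end groups ⇌ links (K = 360 L mol⁻¹, k = 1.10 L mol⁻¹ h⁻¹, Ea = 69.0 kJ mol⁻¹, ΔH = −63.0 kJ mol⁻¹)
    (constants at 0 °C)

8. At the end, beta's second end groups stood at 41.2 % and delta's at 87.4 %. The drain gives beta's reserve as 41.3 %. In the repeat of delta at 15 °C, with 83.9 % links, delta's drain gives 81.0 %, and that flask's second end groups stood at 81 %.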